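**Retrosynthetic overview**
1. The lactone ring (C16, O, C12, C13, C14, C1, C15) is the six-membered carbocycle C16–C12–C13–C14–C1–C15 plus one oxygen, placed next to C12, the only quaternary neighbour of C16. The target therefore goes back to its C15-silyloxymethyl lactone and then, by Baeyer–Villiger oxygen insertion, to a trans-1,4-bridged bicyclo[10.2.2]hexadecan-16-one.
2. The 14-membered ring is opened at C5=C6 (ring-closing metathesis, then diimide). The C3–C4 epoxide comes from a Sharpless epoxidation of a C5 allylic alcohol, and C3=C4 from a Wittig reaction.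
3. C1 is set by Rh/(S)-BINAP vinyl addition to a 6,6-disubstituted cyclohexenone; C17 is added by enolate hydroxymethylation at C15.
4. C11–C12 (quaternary C12 and carbinol C11 together) comes from a Brown allylboration of a geraniol-derived C6–C11 aldehyde (Sharpless epoxidation, Payne hydrolysis) with the allylborane of 1,2-dimethylcyclohexene; the exocyclic methylene is then cut to the C16 ketone.
5. Ring order: cyclohexane (bought), oxirane (step 18), 14-membered carbocycle (step 23), ε-lactone by ring expansion (step 25).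

Key step: step 25

Assumption: cembrane numbering is used (C1 = ring CH bearing C15, C3/C4 = epoxide, C7 = acetoxy carbon, C16 = lactone carbonyl, C17 = methylene), and 1,2-dimethylcyclohexene is taken as a catalogue compound (otherwise two steps from 2-methylcyclohexanone: MeMgBr, then acid-catalysed dehydration).

**Step 1**
Reactants: 1 geraniol
Product: 2 (2S,3S)-2,3-epoxygeraniol
Conditions: Ti(OiPr)4 (cat.), L-(+)-DET, t-BuOOH, 4 Å MS, CH2Cl2, −20 °C
Reagents that add atoms: tert-butyl hydroperoxide, CC(C)(C)OO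
Why: Katsuki–Sharpless asymmetric epoxidation of the allylic alcohol, in which L-(+)-tartrate delivers oxygen to the face that gives the (2S,3S)-epoxide and the remote trisubstituted alkene is left alone.

**Step 2**
Reactants: 2 (2S,3S)-2,3-epoxygeraniol
Product: 3 (2R,3S)-3,7-dimethyloct-6-ene-1,2,3-triol
Conditions: 0.5 M NaOH, t-BuOH/H2O, 75 °C
Reagents that add atoms: water, O
Why: Payne rearrangement followed by hydroxide opening of the terminal epoxide (direct SN2 at the secondary carbon gives the same result) inverts C7 and keeps C8, so the syn epoxide becomes the anti (7R,8S) diol pattern of the target.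

**Step 3**
Reactants: 3 (2R,3S)-3,7-dimethyloct-6-ene-1,2,3-triol
Product: 4 (4R)-4-[(2S)-2-hydroxy-6-methylhept-5-en-2-yl]-2-(4-methoxyphenyl)-1,3-dioxolane (both epimers at the acetal carbon)
Conditions: 4-MeOC6H4CH(OMe)2, PPTS (cat.), CH2Cl2, rt
Reagents that add atoms: 4-methoxybenzaldehyde dimethyl acetal, COC(OC)c1ccc(OC)cc1
Why: Acid-catalysed transacetalisation should close the five-membered acetal on the primary/secondary 1,2-diol and leave the tertiary hydroxyl free; the new acetal centre is a mixture and is destroyed in step 7.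

**Step 4**
Reactants: 4 dioxolane alcohol
Product: 5 tertiary triethylsilyl ether of 4
Conditions: TESOTf, 2,6-lutidine, CH2Cl2, −78 °C
Reagents that add atoms: triethylsilyl trifluoromethanesulfonate, CC[Si](CC)(CC)OS(=O)(=O)C(F)(F)F
Why: Silyl triflate silylation of the tertiary alcohol at low temperature, needed because a free C8 hydroxyl would close a lactol on the C11 aldehyde made next.

**Step 5**
Reactants: 5 tertiary triethylsilyl ether
Product: 6 (4S)-4-[(4R)-2-(4-methoxyphenyl)-1,3-dioxolan-4-yl]-4-(triethylsilyloxy)pentanal (C6–C11 aldehyde)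
Conditions: O3, CH2Cl2/MeOH, NaHCO3, −78 °C (Sudan III end point); Me2S
Reagents that add atoms: ozone, [O-][O+]=O
Why: Ozonolysis with reductive work-up cleaves the electron-rich trisubstituted alkene much faster than ozone attacks the acetal or the anisyl ring, and the indicator stops the reaction at that point.

**Step 6**
Reactants: 6 C6–C11 aldehyde; 7 1,2-dimethylcyclohexene
Product: 10 (1R,4S)-4-[(4R)-2-(4-methoxyphenyl)-1,3-dioxolan-4-yl]-1-[(1S)-1-methyl-2-methylidenecyclohexyl]-4-(triethylsilyloxy)pentan-1-ol, via potassium (2-methylcyclohex-1-en-1-yl)methanide 8 (not isolated), via B-[(2-methylcyclohex-1-en-1-yl)methyl]diisopinocampheylborane 9 (not isolated)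
Conditions: 7, n-BuLi, KOt-Bu, THF, −78 to −45 °C; (−)-Ipc2BOMe, −78 °C; BF3·OEt2; 6, −78 °C; NaOH, H2O2
Reagents that add atoms: none
Why: Brown asymmetric allylboration: Schlosser-base metalation of a methyl group, boron at the primary terminus, then addition through a chair transition state at the ring carbon creates the quaternary C12 (its methyl, cis to CH2B in the reagent, ends up syn to the new hydroxyl) and C11 (Si-face attack dictated by the Ipc groups from (+)-α-pinene) in one operation.

**Step 7**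
Reactants: 10 homoallylic alcohol
Product: 11 C7 p-methoxybenzyl ether with free C6 and C11 hydroxyls (7R,8S,11R,12S)
Conditions: DIBAL-H, CH2Cl2, −78 to 0 °C; Rochelle salt
Reagents that add atoms: none
Why: Reductive opening of the p-methoxybenzylidene acetal by DIBAL-H, where aluminium binds the unhindered primary oxygen, so the PMB group stays on the hindered secondary O7 and the primary C6 hydroxyl is released.

**Step 8**
Reactants: 11 PMB ether diol
Product: 12 C6,C8,C11-tris(triethylsilyl) ether (7R,8S,11R,12S)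
Conditions: TESOTf, 2,6-lutidine, CH2Cl2, −78 to 0 °C
Reagents that add atoms: triethylsilyl trifluoromethanesulfonate, CC[Si](CC)(CC)OS(=O)(=O)C(F)(F)F
Why: Silyl triflate silylation covers the primary and the hindered secondary alcohol together; the primary TES ether is the latent C6 aldehyde and the C11 ether blocks retro-aldol cleavage later.

**Step 9**
Reactants: 12 tris(triethylsilyl) ether
Product: 13 2-methyl-2-(1-silyloxyalkyl)cyclohexanone (C16 ketone; 7R,8S,11R,12R)
Conditions: O3, CH2Cl2/MeOH, pyridine, −78 °C (Sudan III end point); Me2S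
Reagents that add atoms: ozone, [O-][O+]=O
Why: Ozonolysis of the only C=C bond converts the exocyclic methylene into the C16 ketone, giving the protected aldol that a direct ketone aldol could not deliver with stereocontrol.

**Step 10**
Reactants: 13 ketone
Product: 14 6-methyl-6-(1-silyloxyalkyl)cyclohex-2-en-1-one (C15=C1 enone)
Conditions: LDA, THF, −78 °C; PhS(Cl)=Nt-Bu, −78 °C
Reagents that add atoms: none
Why: Mukaiyama dehydrogenation of the lithium enolate with N-tert-butylbenzenesulfinimidoyl chloride; C12 is quaternary, so only the C15 enolate can form.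

**Step 11**
Reactants: 14 enone
Product: 15 3-vinyl ketone (1S,7R,8S,11R,12R)
Conditions: (CH2=CHBO)3·pyridine, [Rh(OH)(cod)]2 (3 mol %), (S)-BINAP, dioxane/H2O (10:1), 40 °C
Reagents that add atoms: 2,4,6-trivinylcyclotriboroxane–pyridine complex, C=CB1OB(C=C)OB(C=C)O1.c1ccncc1
Why: Hayashi–Miyaura rhodium-catalysed 1,4-addition of an alkenylboron reagent; the 1,4-remote C12 centre biases the enone faces only weakly, so (S)-BINAP should set C1 in the sense it gives (S)-3-alkenylcyclohexanones, which puts the vinyl group cis to the C12 methyl.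

**Step 12**
Reactants: 15 vinyl ketone
Product: 16 2-(hydroxymethyl)-3-vinyl ketone (1R,15S drawn; 7R,8S,11R,12R)
Conditions: LDA, THF, −78 °C; CH2O (g), −78 to −40 °C; NH4Cl
Reagents that add atoms: formaldehyde, C=O
Why: Aldol addition of the only possible enolate (C15) to monomeric formaldehyde, expected anti to the C1 vinyl group; the configuration at C15 does not matter because this carbon becomes sp2 in step 27.

**Step 13**
Reactants: 16 hydroxymethyl ketone
Product: 17 C17 tert-butyldimethylsilyl ether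
Conditions: TBSCl, imidazole, DMF, rt
Reagents that add atoms: tert-butyldimethylsilyl chloride, CC(C)(C)[Si](C)(C)Cl
Why: Standard silylation of the primary alcohol stores the future methylene carbon as a silyloxymethyl group that also lowers the migratory aptitude of C15.

**Step 14**
Reactants: 17 vinyl ketone silyl ether
Product: 18 C3 primary alcohol (C1–CH2CH2OH)
Conditions: 9-BBN, THF, 0 °C to rt; NaBO3·4H2O, H2O
Reagents that add atoms: sodium perborate, [Na+].[O-]OB=O
Why: Anti-Markovnikov hydroboration–oxidation; 9-BBN should take the terminal vinyl group far faster than the ketone flanked by a quaternary and a tertiary carbon, and perborate avoids base-induced loss of the β-silyloxy group.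

**Step 15**
Reactants: 18 primary alcohol
Product: 19 C3 aldehyde
Conditions: Dess–Martin periodinane, NaHCO3, CH2Cl2, rt
Reagents that add atoms: none
Why: Buffered Dess–Martin oxidation of the primary alcohol, mild enough for the silyl ethers and the PMB ether.

**Step 16**
Reactants: 19 aldehyde
Product: 20 (E)-2-methyl enal (C3=C4, C5 aldehyde)
Conditions: Ph3P=C(Me)CHO, toluene, 80 °C
Reagents that add atoms: 2-(triphenylphosphoranylidene)propanal, CC(C=O)=P(c1ccccc1)(c1ccccc1)c1ccccc1
Why: Wittig olefination with the stabilised formyl ylide gives the (E)-trisubstituted enal, which fixes the C3=C4 geometry needed for the trans epoxide; the hindered ketone does not react.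

**Step 17**
Reactants: 20 enal
Product: 21 (E)-allylic alcohol (C5–OH)
Conditions: NaBH4, MeOH/CH2Cl2, −78 °C
Reagents that add atoms: none
Why: Borohydride 1,2-reduction of the aldehyde at low temperature; the C16 ketone is shielded on both sides and should survive.

**Step 18**
Reactants: 21 allylic alcohol
Product: 22 (3S,4S)-epoxy alcohol
Conditions: Ti(OiPr)4, L-(+)-DET, t-BuOOH, 4 Å MS, CH2Cl2, −20 °C
Reagents that add atoms: tert-butyl hydroperoxide, CC(C)(C)OO
Why: Katsuki–Sharpless epoxidation of the (E)-2-methyl allylic alcohol; L-(+)-tartrate sets C3 and C4 as (3S,4S) under reagent control, independent of the distant stereocentres.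

**Step 19**
Reactants: 22 epoxy alcohol
Product: 23 C5,C6-dialdehyde (epoxy aldehyde and α-PMB-oxy aldehyde; all stereocentres as in 22)
Conditions: (COCl)2, DMSO, CH2Cl2, −78 to −40 °C; Et3N, to 0 °C
Reagents that add atoms: none
Why: Swern oxidation with excess reagent oxidises the C5 alcohol and converts the primary TES ether at C6 directly into the aldehyde, a known selectivity that leaves secondary and tertiary TES ethers and the TBS ether untouched.

**Step 20**
Reactants: 23 dialdehyde
Product: 24 bis-vinyl compound (vinyl epoxide and C7 PMB-protected allylic ether; 1R,3S,4S,7R,8S,11R,12R,15S)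
Conditions: Ph3PCH3Br, KHMDS, THF, −78 to −20 °C
Reagents that add atoms: methyltriphenylphosphonium bromide, C[P+](c1ccccc1)(c1ccccc1)c1ccccc1.[Br-]
Why: Wittig methylenation of both aldehydes at low temperature, where the hindered ketone is not attacked and the α-alkoxy centre C7 should not epimerise.

**Step 21**
Reactants: 24 bis-vinyl PMB ether
Product: 25 C7 allylic alcohol
Conditions: DDQ, CH2Cl2/pH 7 buffer, 0 °C
Reagents that add atoms: none
Why: Oxidative cleavage of the PMB ether by DDQ under neutral buffer, which spares the vinyl epoxide and the silyl ethers that acid or fluoride would endanger.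

**Step 22**
Reactants: 25 C7 alcohol
Product: 26 C7 acetate (metathesis precursor)
Conditions: Ac2O, DMAP, pyridine, CH2Cl2, rt
Reagents that add atoms: acetic anhydride, CC(=O)OC(C)=O
Why: DMAP-catalysed acylation of the only free hydroxyl places the acetate after the last strongly basic step.

**Step 23**
Reactants: 26 diene
Product: 27 bicyclo[10.2.2] ketone with a C5=C6 double bond (E/Z mixture)
Conditions: Hoveyda–Grubbs II (15 mol %), toluene (1 mM), 80 °C
Reagents that add atoms: none
Why: Ring-closing metathesis of the two terminal alkenes closes the 14-membered ring with loss of ethylene; the trans-1,4 chains on C12 and C1 are both equatorial and span the C13–C14 edge without strain, and the alkene geometry is irrelevant because the bond is saturated next.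

**Step 24**
Reactants: 27 macrocyclic alkene
Product: 28 bridged cyclohexanone (1R,3S,4S,7R,8S,11R,12R,15S)
Conditions: KO2CN=NCO2K, AcOH, pyridine/MeOH, rt
Reagents that add atoms: none
Why: Diimide reduction transfers H2 to the only C=C bond without a metal, so the allylic epoxide and allylic acetate cannot be hydrogenolysed and the ketone is not reduced.

**Step 25**
Reactants: 28 bridged cyclohexanone
Product: 29 ε-lactone with C15 silyloxymethyl group
Conditions: mCPBA, NaHCO3, CH2Cl2, 0 °C to rt
Reagents that add atoms: 3-chloroperbenzoic acid, OOC(=O)c1cccc(Cl)c1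
Why: mCPBA adds to the C16 carbonyl and, in the Criegee adduct, the C12–C16 bond antiperiplanar to the O–O bond shifts to oxygen with loss of 3-chlorobenzoate, which forms the O–C12 and C16–O bonds. The closest known reaction type is the peracid Baeyer–Villiger oxidation of 2,2-disubstituted cyclohexanones to ε-lactones with migration of the quaternary carbon. The seven-membered ring (C16, O, C12, C13, C14, C1, C15) is closed by ring expansion of the six-membered ketone through this 1,2-shift and not by a cyclisation, so no closure onto the tertiary C12 oxygen is needed. No stereocentre is created: C12 migrates with retention and carries its configuration from step 6 into the C–O centre, while C15 is erased in step 27. The step needs C12 and not C15 to migrate, which the substrate secures because both carry one β-oxygen but C12 is fully substituted and C15 only secondary. It also needs chemoselectivity, which holds because no C=C bond is left after step 24 and the bicarbonate buffer protects the epoxide, the acetate and the silyl ethers.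

**Step 26**
Reactants: 29 silylated lactone
Product: 30 trihydroxy lactone (C8, C11, C17 hydroxyls free)
Conditions: HF·pyridine, pyridine, THF, 0 °C to rt
Reagents that add atoms: none
Why: Buffered fluoride desilylation removes the primary TBS and both TES ethers in one operation under conditions that trisubstituted epoxides and acetates normally tolerate.

**Step 27**
Reactants: 30 trihydroxy lactone
Product: 32 CNP0174704.2 (target), via primary mesylate 31 (not isolated)
Conditions: MsCl, Et3N, CH2Cl2, −20 °C; DBU, rt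
Reagents that add atoms: none
Why: Selective sulfonylation of the primary hydroxyl (the C11 hydroxyl is neopentyl-like, the C8 hydroxyl tertiary) followed by E1cB elimination with DBU unveils the C15=C17 methylene conjugated to the lactone.

**Compound list**
1 | geraniol | CC(C)=CCC/C(C)=C/CO | starting material
2 | (2S,3S)-2,3-epoxygeraniol | OC[C@@H]1O[C@@]1(C)CCC=C(C)C | intermediate
3 | (2R,3S)-3,7-dimethyloct-6-ene-1,2,3-triol | OC[C@@H](O)[C@@](C)(O)CCC=C(C)C | intermediate
4 | (4R)-4-[(2S)-2-hydroxy-6-methylhept-5-en-2-yl]-2-(4-methoxyphenyl)-1,3-dioxolane, acetal epimers | COc1ccc(cc1)C1OC[C@@H](O1)[C@@](C)(O)CCC=C(C)C | intermediate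
5 | tertiary triethylsilyl ether of 4 | COc1ccc(cc1)C1OC[C@@H](O1)[C@@](C)(O[Si](CC)(CC)CC)CCC=C(C)C | intermediate
6 | (4S)-4-[(4R)-2-(4-methoxyphenyl)-1,3-dioxolan-4-yl]-4-(triethylsilyloxy)pentanal | COc1ccc(cc1)C1OC[C@@H](O1)[C@@](C)(O[Si](CC)(CC)CC)CCC=O | intermediate
7 | 1,2-dimethylcyclohexene | CC1=C(C)CCCC1 | starting material
8 | potassium (2-methylcyclohex-1-en-1-yl)methanide | [CH2-]C1=C(C)CCCC1.[K+] | intermediate
9 | B-[(2-methylcyclohex-1-en-1-yl)methyl]diisopinocampheylborane, Ipc groups from (+)-α-pinene | CC1=C(CB([C@@H]2C[C@@H]3C[C@H]([C@H]2C)C3(C)C)[C@@H]2C[C@@H]3C[C@H]([C@H]2C)C3(C)C)CCCC1 | intermediate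
10 | homoallylic alcohol (C11 R, C12 S, exocyclic methylene at C16, C6/C7 PMP acetal, C8 OTES) | COc1ccc(cc1)C1OC[C@@H](O1)[C@@](C)(O[Si](CC)(CC)CC)CC[C@@H](O)[C@@]2(C)CCCCC2=C | intermediate
11 | C7 PMB ether, C6 and C11 hydroxyls free | OC[C@@H](OCc1ccc(OC)cc1)[C@@](C)(O[Si](CC)(CC)CC)CC[C@@H](O)[C@@]2(C)CCCCC2=C | intermediate
12 | C6,C8,C11-tris(triethylsilyl) ether, C7 PMB ether | CC[Si](CC)(CC)OC[C@@H](OCc1ccc(OC)cc1)[C@@](C)(O[Si](CC)(CC)CC)CC[C@@H](O[Si](CC)(CC)CC)[C@@]2(C)CCCCC2=C | intermediate
13 | C16 ketone (2,2-disubstituted cyclohexanone) | CC[Si](CC)(CC)OC[C@@H](OCc1ccc(OC)cc1)[C@@](C)(O[Si](CC)(CC)CC)CC[C@@H](O[Si](CC)(CC)CC)[C@@]2(C)CCCCC2=O | intermediate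
14 | C15=C1 enone (6,6-disubstituted cyclohex-2-enone) | CC[Si](CC)(CC)OC[C@@H](OCc1ccc(OC)cc1)[C@@](C)(O[Si](CC)(CC)CC)CC[C@@H](O[Si](CC)(CC)CC)[C@@]2(C)CCC=CC2=O | intermediate
15 | C1 vinyl ketone (vinyl cis to the C12 methyl) | CC[Si](CC)(CC)OC[C@@H](OCc1ccc(OC)cc1)[C@@](C)(O[Si](CC)(CC)CC)CC[C@@H](O[Si](CC)(CC)CC)[C@@]2(C)CC[C@H](C=C)CC2=O | intermediate
16 | C15 hydroxymethyl ketone (CH2OH trans to vinyl) | CC[Si](CC)(CC)OC[C@@H](OCc1ccc(OC)cc1)[C@@](C)(O[Si](CC)(CC)CC)CC[C@@H](O[Si](CC)(CC)CC)[C@@]2(C)CC[C@H](C=C)[C@@H](CO)C2=O | intermediate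
17 | C17 TBS ether | CC[Si](CC)(CC)OC[C@@H](OCc1ccc(OC)cc1)[C@@](C)(O[Si](CC)(CC)CC)CC[C@@H](O[Si](CC)(CC)CC)[C@@]2(C)CC[C@H](C=C)[C@@H](CO[Si](C)(C)C(C)(C)C)C2=O | intermediate
18 | C3 primary alcohol | CC[Si](CC)(CC)OC[C@@H](OCc1ccc(OC)cc1)[C@@](C)(O[Si](CC)(CC)CC)CC[C@@H](O[Si](CC)(CC)CC)[C@@]2(C)CC[C@H](CCO)[C@@H](CO[Si](C)(C)C(C)(C)C)C2=O | intermediate
19 | C3 aldehyde | CC[Si](CC)(CC)OC[C@@H](OCc1ccc(OC)cc1)[C@@](C)(O[Si](CC)(CC)CC)CC[C@@H](O[Si](CC)(CC)CC)[C@@]2(C)CC[C@H](CC=O)[C@@H](CO[Si](C)(C)C(C)(C)C)C2=O | intermediate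
20 | (E)-2-methyl enal (C3=C4, C5 aldehyde) | CC[Si](CC)(CC)OC[C@@H](OCc1ccc(OC)cc1)[C@@](C)(O[Si](CC)(CC)CC)CC[C@@H](O[Si](CC)(CC)CC)[C@@]2(C)CC[C@H](C/C=C(\C)C=O)[C@@H](CO[Si](C)(C)C(C)(C)C)C2=O | intermediate
21 | (E)-allylic alcohol (C5–OH) | CC[Si](CC)(CC)OC[C@@H](OCc1ccc(OC)cc1)[C@@](C)(O[Si](CC)(CC)CC)CC[C@@H](O[Si](CC)(CC)CC)[C@@]2(C)CC[C@H](C/C=C(\C)CO)[C@@H](CO[Si](C)(C)C(C)(C)C)C2=O | intermediate
22 | (3S,4S)-epoxy alcohol | CC[Si](CC)(CC)OC[C@@H](OCc1ccc(OC)cc1)[C@@](C)(O[Si](CC)(CC)CC)CC[C@@H](O[Si](CC)(CC)CC)[C@@]2(C)CC[C@H](C[C@@H]3O[C@@]3(C)CO)[C@@H](CO[Si](C)(C)C(C)(C)C)C2=O | intermediate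
23 | C5,C6-dialdehyde | O=C[C@@H](OCc1ccc(OC)cc1)[C@@](C)(O[Si](CC)(CC)CC)CC[C@@H](O[Si](CC)(CC)CC)[C@@]2(C)CC[C@H](C[C@@H]3O[C@@]3(C)C=O)[C@@H](CO[Si](C)(C)C(C)(C)C)C2=O | intermediate
24 | bis-vinyl compound, C7 PMB ether | C=C[C@@H](OCc1ccc(OC)cc1)[C@@](C)(O[Si](CC)(CC)CC)CC[C@@H](O[Si](CC)(CC)CC)[C@@]2(C)CC[C@H](C[C@@H]3O[C@@]3(C)C=C)[C@@H](CO[Si](C)(C)C(C)(C)C)C2=O | intermediate
25 | bis-vinyl compound, C7 alcohol | C=C[C@@H](O)[C@@](C)(O[Si](CC)(CC)CC)CC[C@@H](O[Si](CC)(CC)CC)[C@@]2(C)CC[C@H](C[C@@H]3O[C@@]3(C)C=C)[C@@H](CO[Si](C)(C)C(C)(C)C)C2=O | intermediate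
26 | bis-vinyl compound, C7 acetate | C=C[C@@H](OC(C)=O)[C@@](C)(O[Si](CC)(CC)CC)CC[C@@H](O[Si](CC)(CC)CC)[C@@]2(C)CC[C@H](C[C@@H]3O[C@@]3(C)C=C)[C@@H](CO[Si](C)(C)C(C)(C)C)C2=O | intermediate
27 | bicyclo[10.2.2] ketone with C5=C6 alkene | [C@H]1(CO[Si](C)(C)C(C)(C)C)C(=O)[C@]2(C)CC[C@@H]1C[C@@H]1O[C@@]1(C)C=C[C@@H](OC(C)=O)[C@@](C)(O[Si](CC)(CC)CC)CC[C@H]2O[Si](CC)(CC)CC | intermediate
28 | bridged cyclohexanone (Baeyer–Villiger precursor) | [C@H]1(CO[Si](C)(C)C(C)(C)C)C(=O)[C@]2(C)CC[C@@H]1C[C@@H]1O[C@@]1(C)CC[C@@H](OC(C)=O)[C@@](C)(O[Si](CC)(CC)CC)CC[C@H]2O[Si](CC)(CC)CC | intermediate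
29 | ε-lactone with C15 silyloxymethyl group | [C@H]1(CO[Si](C)(C)C(C)(C)C)C(=O)O[C@]2(C)CC[C@@H]1C[C@@H]1O[C@@]1(C)CC[C@@H](OC(C)=O)[C@@](C)(O[Si](CC)(CC)CC)CC[C@H]2O[Si](CC)(CC)CC | intermediate
30 | trihydroxy lactone | [C@H]1(CO)C(=O)O[C@]2(C)CC[C@@H]1C[C@@H]1O[C@@]1(C)CC[C@@H](OC(C)=O)[C@@](C)(O)CC[C@H]2O | intermediate
31 | primary mesylate of 30 | [C@H]1(COS(C)(=O)=O)C(=O)O[C@]2(C)CC[C@@H]1C[C@@H]1O[C@@]1(C)CC[C@@H](OC(C)=O)[C@@](C)(O)CC[C@H]2O | intermediate
32 | CNP0174704.2 (1R,3S,4S,7R,8S,11R,12R) | C=C1C(=O)O[C@]2(C)CC[C@@H]1C[C@@H]1O[C@@]1(C)CC[C@@H](OC(C)=O)[C@@](C)(O)CC[C@H]2O | target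

**Step count and risks**
Total step count: 27. Longest linear sequence: 27 steps (geraniol to target; 1,2-dimethylcyclohexene enters at step 6).

Steps most likely to fail:

1. Step 25 (key step). The risk is slow peracid addition to a carbonyl that is branched on both α-carbons and sits in a bridged ring, so that over a long reaction time acid-promoted opening of the epoxide competes. Fallback: set out from 28 and remove the three silyl groups first (HF·pyridine, pyridine) to give the trihydroxy ketone F1. Oxidise F1 with mCPBA/NaHCO3; the free C11 and C17 hydroxyls hydrogen-bond to the peracid and the carbonyl, and the bulky silyl ethers no longer shield C16. This gives the lactone directly and returns to the route at 30.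

2. Step 23. The risk is slow loading of ruthenium on both termini (a vinyl group on the fully substituted epoxide carbon and a vinyl group next to the acetoxy carbon), so that oligomerisation outruns ring closure. Fallback: set out from 20 and postpone the epoxide. Swern oxidation turns the primary TES ether into the aldehyde, giving the enal aldehyde F2. Wittig methylenation of both aldehydes gives the triene F3, whose C1 chain now ends in a less hindered 1,3-diene. DDQ gives the C7 alcohol F4 and acetylation the acetate F5. Ring-closing metathesis through the diene terminus gives the macrocyclic 3,5-diene F6. Diimide reduces only the disubstituted C5=C6 bond to give the macrocyclic trisubstituted alkene F7. Shi epoxidation with the L-fructose-derived (ent) ketone, the antipode needed for the (3S,4S) epoxide, returns to the route at 28.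

3. Step 6. The risk is metalation of a ring allylic CH2 in competition with the methyl group, and incomplete facial control by the Ipc ligands with this hindered allyl unit. Fallback: set out from 6 and use a regiodefined allylboron reagent. 2-Methylcyclohexanone is converted (Tf2O, 2,6-di-tert-butyl-4-methylpyridine) into the more substituted enol triflate F8. Palladium-catalysed Suzuki coupling of F8 with bis(pinacolato)borylmethane gives the allylboronate F9. F9 adds to 6 under chiral phosphoric acid catalysis (the TRIP antipode that directs Si-face attack) through the same chair transition state, and the route is rejoined at 10.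

**Further compounds**
F1 | step 25 | trihydroxy bridged ketone | [C@H]1(CO)C(=O)[C@]2(C)CC[C@@H]1C[C@@H]1O[C@@]1(C)CC[C@@H](OC(C)=O)[C@@](C)(O)CC[C@H]2O
F2 | step 23 | enal with C6 aldehyde | O=C[C@@H](OCc1ccc(OC)cc1)[C@@](C)(O[Si](CC)(CC)CC)CC[C@@H](O[Si](CC)(CC)CC)[C@@]2(C)CC[C@H](C/C=C(\C)C=O)[C@@H](CO[Si](C)(C)C(C)(C)C)C2=O
F3 | step 23 | triene, C7 PMB ether | C=C[C@@H](OCc1ccc(OC)cc1)[C@@](C)(O[Si](CC)(CC)CC)CC[C@@H](O[Si](CC)(CC)CC)[C@@]2(C)CC[C@H](C/C=C(\C)C=C)[C@@H](CO[Si](C)(C)C(C)(C)C)C2=O
F4 | step 23 | triene, C7 alcohol | C=C[C@@H](O)[C@@](C)(O[Si](CC)(CC)CC)CC[C@@H](O[Si](CC)(CC)CC)[C@@]2(C)CC[C@H](C/C=C(\C)C=C)[C@@H](CO[Si](C)(C)C(C)(C)C)C2=O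
F5 | step 23 | triene, C7 acetate | C=C[C@@H](OC(C)=O)[C@@](C)(O[Si](CC)(CC)CC)CC[C@@H](O[Si](CC)(CC)CC)[C@@]2(C)CC[C@H](C/C=C(\C)C=C)[C@@H](CO[Si](C)(C)C(C)(C)C)C2=O
F6 | step 23 | macrocyclic 3,5-diene ketone | [C@H]1(CO[Si](C)(C)C(C)(C)C)C(=O)[C@]2(C)CC[C@@H]1C/C=C(\C)C=C[C@@H](OC(C)=O)[C@@](C)(O[Si](CC)(CC)CC)CC[C@H]2O[Si](CC)(CC)CC
F7 | step 23 | macrocyclic (E)-3-ene ketone | [C@H]1(CO[Si](C)(C)C(C)(C)C)C(=O)[C@]2(C)CC[C@@H]1C/C=C(\C)CC[C@@H](OC(C)=O)[C@@](C)(O[Si](CC)(CC)CC)CC[C@H]2O[Si](CC)(CC)CC
F8 | step 6 | 2-methylcyclohex-1-en-1-yl trifluoromethanesulfonate | CC1=C(OS(=O)(=O)C(F)(F)F)CCCC1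
F9 | step 6 | 4,4,5,5-tetramethyl-2-[(2-methylcyclohex-1-en-1-yl)methyl]-1,3,2-dioxaborolane | CC1=C(CB2OC(C)(C)C(C)(C)O2)CCCC1
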